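The four C–Br bonds of ring A are disconnected together. The key step exploits that each C–H carbon of the guaiacol-derived ring A (C3–C6; C1 bears the bridging oxygen, C2 the methoxy group) lies ortho or para to one of these two oxygens, whereas ring B already holds both bromines and a nitro group on the carbon that later becomes C–OH. One iron-catalysed bromination should therefore place four bromines on ring A and spare the deactivated ring B. The precursor is the ether 1,5-dibromo-3-(2-methoxyphenoxy)-2-nitrobenzene, made by fluoride displacement with guaiacol; nitro is finally exchanged for hydroxyl via the aniline and its diazonium salt.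

Key step: step 3

Assumption: the target has no stereocentre and its diaryl ether axis rotates freely, so it is one achiral compound and no stereocontrol is needed.

Step 1
Reactants: 1 2,4-dibromo-6-fluoroaniline
Product: 4 1,5-dibromo-3-fluoro-2-nitrobenzene, via hydroxylamine 2 (not isolated), via nitrosoarene 3 (not isolated)
Conditions: mCPBA (4 equiv), ClCH2CH2Cl, reflux
Reagents that add atoms: mCPBA (3-chloroperoxybenzoic acid), O=C(OO)c1cccc(Cl)c1
Why: Peracid N-oxidation of an arylamine to a nitroarene: mCPBA transfers oxygen to nitrogen three times (amine to 2 to 3 to 4), the two ortho halogens of this weakly basic aniline should hold back azo and azoxy condensation, and the C–F and C–Br bonds are inert to the oxidant.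

Step 2
Reactants: 4 1,5-dibromo-3-fluoro-2-nitrobenzene; 5 guaiacol (2-methoxyphenol)
Product: 6 1,5-dibromo-3-(2-methoxyphenoxy)-2-nitrobenzene
Conditions: K2CO3 (1.5 equiv), 5 (1.0 equiv), DMF, rt to 50 °C
Reagents that add atoms: none
Why: Nucleophilic aromatic substitution (SNAr, addition–elimination through a Meisenheimer complex): the phenoxide of 5 attacks the carbon ortho to the nitro group and fluoride, the fastest leaving group in this mechanism, departs, so with one equivalent of phenol at mild temperature the ortho and para bromides should stay in place.

Step 3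
Reactants: 6 1,5-dibromo-3-(2-methoxyphenoxy)-2-nitrobenzene; 7 bromine
Product: 11 1,5-dibromo-2-nitro-3-(2,3,4,5-tetrabromo-6-methoxyphenoxy)benzene, via monobromide 8 (not isolated), via dibromide 9 (not isolated), via tribromide 10 (not isolated)
Conditions: Br2 (4.3 equiv, in portions), Fe powder (10 mol%), ClCH2CH2Cl, 0 °C to 50 °C, dark, N2 sweep
Reagents that add atoms: bromine (7), BrBr
Why: Iron is converted in the flask into FeBr3, which polarises Br2 for four successive electrophilic aromatic substitutions (σ-complex, then loss of HBr) at C3–C6 of ring A, every one of which is ortho or para to the methoxy oxygen or the bridging oxygen. The two para carbons should react first (C5 giving 8, then C4 giving 9, as in the dibromination of veratrole), and the two flanked ortho carbons follow under Lewis-acid catalysis and gentle warming (10 is drawn with the third bromine next to the stronger methoxy donor; the order of the last two substitutions does not change the outcome). The closest known reaction type is the exhaustive Lewis-acid-promoted bromination of guaiacol and veratrole to their tetrabromo derivatives. No ring is formed and no stereocentre arises, so the only demand is chemoselectivity: four substitutions on ring A before any on ring B, with the O–CH3 bond kept. The substrate should secure this because ring A keeps two oxygen donors, whereas ring B has a single oxygen donor opposed by a nitro group and two bromines, its two C–H carbons each sit between two substituents, and the nitro group beside the bridging oxygen lowers that oxygen's donor strength. A small measured excess of bromine added in portions, monitoring of the last substitution and removal of HBr in the nitrogen stream should stop the reaction at 11.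

Step 4
Reactants: 11 1,5-dibromo-2-nitro-3-(2,3,4,5-tetrabromo-6-methoxyphenoxy)benzene
Product: 14 2,4-dibromo-6-(2,3,4,5-tetrabromo-6-methoxyphenoxy)aniline, via nitrosoarene 12 (not isolated), via hydroxylamine 13 (not isolated)
Conditions: Fe powder (6 equiv), AcOH/EtOH/THF, 70 °C
Reagents that add atoms: none
Why: Béchamp-type reduction: stepwise electron transfer from iron with protonation by acetic acid takes the nitro group through 12 and 13 to the amine, and unlike catalytic hydrogenation it should leave all six aryl C–Br bonds and both ether links untouched.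

Step 5
Reactants: 14 2,4-dibromo-6-(2,3,4,5-tetrabromo-6-methoxyphenoxy)aniline
Product: 16 2,4-dibromo-6-(2,3,4,5-tetrabromo-6-methoxyphenoxy)phenol, via diazonium salt 15 (not isolated)
Conditions: NaNO2 (1.1 equiv), conc. H2SO4/AcOH, 0–10 °C; then ice-water, Cu(NO3)2·3H2O (large excess), Cu2O (0.5 equiv, in portions), rt
Reagents that add atoms: water, O (oxygen of the new hydroxyl); sodium nitrite, [Na+].[O-]N=O (second nitrogen of intermediate 15 only)
Why: Diazotisation of the weakly basic, hindered aniline with nitrosylsulfuric acid followed by copper-mediated hydroxydediazoniation (Sandmeyer-type hydroxylation): Cu(I) reduces 15 to an aryl radical that Cu(II)-bound water converts into the phenol at room temperature with regeneration of Cu(I), which avoids the hot acid and free aryl cation that the neighbouring methoxy oxygen could intercept.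

Compound list
1 | 2,4-dibromo-6-fluoroaniline | Nc1c(F)cc(Br)cc1Br | starting material
2 | N-(2,4-dibromo-6-fluorophenyl)hydroxylamine [not isolated] | ONc1c(F)cc(Br)cc1Br | intermediate
3 | 1,5-dibromo-3-fluoro-2-nitrosobenzene [not isolated] | O=Nc1c(F)cc(Br)cc1Br | intermediate
4 | 1,5-dibromo-3-fluoro-2-nitrobenzene | O=[N+]([O-])c1c(F)cc(Br)cc1Br | intermediate
5 | guaiacol (2-methoxyphenol) | COc1ccccc1O | starting material
6 | 1,5-dibromo-3-(2-methoxyphenoxy)-2-nitrobenzene | COc1ccccc1Oc1cc(Br)cc(Br)c1[N+](=O)[O-] | intermediate
7 | bromine | BrBr | starting material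
8 | 1,5-dibromo-3-(5-bromo-2-methoxyphenoxy)-2-nitrobenzene [not isolated] | COc1ccc(Br)cc1Oc1cc(Br)cc(Br)c1[N+](=O)[O-] | intermediate
9 | 1,5-dibromo-3-(4,5-dibromo-2-methoxyphenoxy)-2-nitrobenzene [not isolated] | COc1cc(Br)c(Br)cc1Oc1cc(Br)cc(Br)c1[N+](=O)[O-] | intermediate
10 | 1,5-dibromo-2-nitro-3-(3,4,5-tribromo-2-methoxyphenoxy)benzene [not isolated] | COc1c(Br)c(Br)c(Br)cc1Oc1cc(Br)cc(Br)c1[N+](=O)[O-] | intermediate
11 | 1,5-dibromo-2-nitro-3-(2,3,4,5-tetrabromo-6-methoxyphenoxy)benzene | COc1c(Br)c(Br)c(Br)c(Br)c1Oc1cc(Br)cc(Br)c1[N+](=O)[O-] | intermediate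
12 | 1,5-dibromo-2-nitroso-3-(2,3,4,5-tetrabromo-6-methoxyphenoxy)benzene [not isolated] | COc1c(Br)c(Br)c(Br)c(Br)c1Oc1cc(Br)cc(Br)c1N=O | intermediate
13 | N-[2,4-dibromo-6-(2,3,4,5-tetrabromo-6-methoxyphenoxy)phenyl]hydroxylamine [not isolated] | COc1c(Br)c(Br)c(Br)c(Br)c1Oc1cc(Br)cc(Br)c1NO | intermediate
14 | 2,4-dibromo-6-(2,3,4,5-tetrabromo-6-methoxyphenoxy)aniline | COc1c(Br)c(Br)c(Br)c(Br)c1Oc1cc(Br)cc(Br)c1N | intermediate
15 | 2,4-dibromo-6-(2,3,4,5-tetrabromo-6-methoxyphenoxy)benzenediazonium hydrogensulfate [not isolated] | COc1c(Br)c(Br)c(Br)c(Br)c1Oc1cc(Br)cc(Br)c1[N+]#N.OS(=O)(=O)[O-] | intermediate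
16 | 2,4-dibromo-6-(2,3,4,5-tetrabromo-6-methoxyphenoxy)phenol (achiral) | COc1c(Br)c(Br)c(Br)c(Br)c1Oc1cc(Br)cc(Br)c1O | target

Total step count: 5. Longest linear sequence: 5 steps (1 to 16); guaiacol 5 enters at step 2 and bromine 7 at step 3.

Steps most likely to fail

Step 3 (key step). The fourth substitution on the already tribrominated ring A may become slower than attack on a ring B C–H carbon or than cleavage of the O–methyl bond by HBr and the Lewis acid. Over-bromination or demethylation would then set in before ring A is full. Fallback: the ring A C–Br bonds would be made before the ether bond. Guaiacol 5 would be perbrominated with bromine 7 and catalytic iron in CHCl3 to 3,4,5,6-tetrabromo-2-methoxyphenol F1. Its caesium phenoxide (Cs2CO3, DMSO, 60–80 °C) would then displace the fluoride of 4 in an SNAr reaction. This sets out from 5 (with 4 and 7) and comes back to the route at 11.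

Step 5. After loss of nitrogen the aryl radical, or an aryl cation if the copper path is slow, may be captured within the molecule by ring A. Attack on the methoxy oxygen or on an ipso carbon, with loss of methyl or bromine, would close a third ring. Hydrogen abstraction to the reduced arene is a second diversion. The weakly basic, poorly soluble aniline may also diazotise incompletely. Fallback: a formyl group would serve as the latent hydroxyl, so that no diazonium ion is needed.
- Guaiacol 5 and purchased 2,4-dibromo-6-fluorobenzaldehyde F2 would give, by SNAr (K2CO3, DMF, 90 °C), 2,4-dibromo-6-(2-methoxyphenoxy)benzaldehyde F3.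
- Bromine 7 with catalytic iron would fill ring A as in step 3, the formyl group now deactivating ring B, to give 2,4-dibromo-6-(2,3,4,5-tetrabromo-6-methoxyphenoxy)benzaldehyde F4.
- Baeyer–Villiger oxidation with mCPBA (CH2Cl2, rt) should give 2,4-dibromo-6-(2,3,4,5-tetrabromo-6-methoxyphenoxy)phenyl formate F5, and K2CO3 in methanol would cleave the formate.

This sets out from 5 and comes back to the route at the target 16.

Step 1. Oxygen transfer to the hindered, electron-poor nitrogen may stall at the nitroso stage, or partly oxidised species may condense to azoxy dimers. Fallback: the amino group would be replaced instead of oxidised, by a Sandmeyer-type nitro-dediazoniation. Aniline 1 would be diazotised with NaNO2 in aqueous HBF4 at 0 °C to 2,4-dibromo-6-fluorobenzenediazonium tetrafluoroborate F6, collected by filtration. Treatment with excess NaNO2 and copper powder in water at rt should exchange N2 for NO2. This sets out from 1 and comes back to the route at 4.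

Further compounds
F1 | step 3 | 3,4,5,6-tetrabromo-2-methoxyphenol | COc1c(Br)c(Br)c(Br)c(Br)c1O
F2 | step 5 | 2,4-dibromo-6-fluorobenzaldehyde (purchased) | O=Cc1c(F)cc(Br)cc1Br
F3 | step 5 | 2,4-dibromo-6-(2-methoxyphenoxy)benzaldehyde | COc1ccccc1Oc1cc(Br)cc(Br)c1C=O
F4 | step 5 | 2,4-dibromo-6-(2,3,4,5-tetrabromo-6-methoxyphenoxy)benzaldehyde | COc1c(Br)c(Br)c(Br)c(Br)c1Oc1cc(Br)cc(Br)c1C=O
F5 | step 5 | 2,4-dibromo-6-(2,3,4,5-tetrabromo-6-methoxyphenoxy)phenyl formate | COc1c(Br)c(Br)c(Br)c(Br)c1Oc1cc(Br)cc(Br)c1OC=O
F6 | step 1 | 2,4-dibromo-6-fluorobenzenediazonium tetrafluoroborate | N#[N+]c1c(F)cc(Br)cc1Br.F[B-](F)(F)F
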